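**Retrosynthetic overview**

1. Daucane numbering: five-membered ring C1(CH3)–C2–C3–C4(OH)(iPr)–C5, seven-membered ring C5–C6(O-acyl)–C7–C8(CH3)–C9–C10–C1. The veratroate (C6–O acyl bond) and the 8,9-epoxide (from the C8=C9 alkene, directed by C6–OH) are disconnected last, back to diol 26.
2. In 26, C6–OH comes from 1,3-anti reduction of a C6 ketone, C5–H from equilibration next to that ketone, and the C4 carbinol from isopropyl addition to the cyclopentanone carbonyl of bicyclic 1,3-diketone 21 (as its C6 silyl enol ether 22); all three are read from the angular C1 methyl.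
3. Key disconnection C7–C8, closing the seven-membered ring by nickel-electrocatalytic decarboxylative alkenylation (17 → 19). Enabling feature: C8 is the methyl-bearing sp2 carbon of the cis-trisubstituted C8=C9 alkene inside the seven-membered ring (the retron of the epoxide), so it can be a Z-alkenyl iodide carbon; C7 is a CH2 next to the oxygenated C6, i.e. the α-carbon of an aldol-derived β-silyloxy acid that becomes a primary radical on decarboxylation.
4. 17 comes from a three-component assembly on a cyclopentenone: asymmetric conjugate methylation of 3-allylcyclopentenone 3 (sets C1), aldol of the regiodefined enolate with aldehyde 6 (C6, C7, carboxyl carbon), and allyl → Z-3-iodobut-2-enyl (C9, C8) by Lemieux–Johnson cleavage and Stork–Zhao olefination.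
5. Ring order: five-membered ring present from 1; seven-membered ring in step 9; oxirane in step 15.

Key step: step 9

Assumption: the aldol in step 3 is not expected to be highly diastereoselective at C5/C6; compounds 8–20 are drawn as the expected major isomer (anti aldol, side chain trans to the larger C1 substituent), and every other C5/C6 diastereomer takes the same steps and converges at diketone 21.

**Route**

Step 1
Reactants: 1 3-ethoxycyclopent-2-en-1-one
Product: 3 3-allylcyclopent-2-en-1-one, via bromomagnesium alkoxide adduct 2 (not isolated)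
Conditions: allylMgBr, THF, 0 °C; then 1 M HCl, 0 °C
Reagents that add atoms: allylmagnesium bromide, C=CC[Mg]Br
Why: Stork–Danheiser enone synthesis: 1,2-addition of the Grignard reagent to the vinylogous ester carbonyl gives 2, and acid hydrolysis of its enol ether with loss of water transposes the enone and leaves the allyl group (C10, C9) on the β-carbon (C1); no stereocentre is formed.

Step 2
Reactants: 3 3-allylcyclopent-2-en-1-one
Product: 5 (R)-3-allyl-3-methyl-1-(trimethylsilyloxy)cyclopent-1-ene, via dimethylaluminium enolate 4 (not isolated)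
Conditions: Me3Al, copper thiophene-2-carboxylate (CuTC, cat.), chiral phosphoramidite ligand (cat.), Et2O, −30 °C; then TMSOTf, −30 → 0 °C
Reagents that add atoms: trimethylaluminium, C[Al](C)C; trimethylsilyl triflate, C[Si](C)(C)OS(=O)(=O)C(F)(F)F
Why: Copper-catalysed asymmetric conjugate addition of a trialkylaluminium to a β-substituted cyclopentenone should create the quaternary C1 centre with R configuration under ligand control (methyl delivered to the Si face of the β-carbon), and O-silylation of aluminium enolate 4 stores the C4–C5 enolate regiospecifically.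

Step 3
Reactants: 5 (R)-3-allyl-3-methyl-1-(trimethylsilyloxy)cyclopent-1-ene; 6 3-(tert-butyldimethylsilyloxy)propanal
Product: 9 (2S,3R)-3-allyl-2-[(1S)-1,3-bis(tert-butyldimethylsilyloxy)propyl]-3-methylcyclopentan-1-one, via lithium enolate 7 (not isolated), via lithium aldolate 8 (not isolated)
Conditions: MeLi, THF, 0 °C; 6, −78 °C; then TBSOTf, −78 → 0 °C
Reagents that add atoms: tert-butyldimethylsilyl triflate, CC(C)(C)[Si](C)(C)OS(=O)(=O)C(F)(F)F
Why: Methyllithium cleaves the silyl enol ether to the regiodefined lithium enolate 7, whose aldol addition to 6 (closed transition state of the ring E-enolate, anti adduct, side chain mainly trans to the larger allyl group) gives 8, which is silylated in the same flask; the C5 and C6 centres made here need no control because both are erased in step 11.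

Step 4
Reactants: 9 (2S,3R)-3-allyl-2-[(1S)-1,3-bis(tert-butyldimethylsilyloxy)propyl]-3-methylcyclopentan-1-one
Product: 11 2-[(1R,2S)-2-[(1S)-1,3-bis(tert-butyldimethylsilyloxy)propyl]-1-methyl-3-oxocyclopentyl]acetaldehyde, via vicinal diol 10 (not isolated)
Conditions: OsO4 (cat.), NaIO4, 2,6-lutidine, dioxane/H2O, rt
Reagents that add atoms: osmium tetroxide, O=[Os](=O)(=O)=O; sodium periodate, [Na+].[O-]I(=O)(=O)=O
Why: Lemieux–Johnson oxidation: catalytic dihydroxylation of the only alkene to diol 10 and periodate cleavage give the C9 aldehyde without touching a stereocentre.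

Step 5
Reactants: 11 2-[(1R,2S)-2-[(1S)-1,3-bis(tert-butyldimethylsilyloxy)propyl]-1-methyl-3-oxocyclopentyl]acetaldehyde
Product: 12 (2S,3R)-2-[(1S)-1,3-bis(tert-butyldimethylsilyloxy)propyl]-3-[(2Z)-3-iodobut-2-en-1-yl]-3-methylcyclopentan-1-one
Conditions: EtPPh3I, n-BuLi, THF; I2, −78 °C; NaN(SiMe3)2, −20 °C; then 11, −78 °C
Reagents that add atoms: ethyltriphenylphosphonium iodide, CC[P+](c1ccccc1)(c1ccccc1)c1ccccc1.[I-]; iodine, [I][I]
Why: Stork–Zhao olefination: the α-iodo ylide adds to the unhindered aldehyde far faster than to the hindered ketone and should give the Z-alkenyl iodide (iodine cis to C10) under kinetic control, which fixes the cis geometry later needed in the ring.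

Step 6
Reactants: 12 (2S,3R)-2-[(1S)-1,3-bis(tert-butyldimethylsilyloxy)propyl]-3-[(2Z)-3-iodobut-2-en-1-yl]-3-methylcyclopentan-1-one
Product: 13 (2S,3R)-2-[(1S)-1-(tert-butyldimethylsilyloxy)-3-hydroxypropyl]-3-[(2Z)-3-iodobut-2-en-1-yl]-3-methylcyclopentan-1-one
Conditions: HF·pyridine, pyridine, THF, 0 °C
Reagents that add atoms: none
Why: Buffered HF·pyridine removes the primary silyl ether much faster than the hindered secondary one at C6.

Step 7
Reactants: 13 (2S,3R)-2-[(1S)-1-(tert-butyldimethylsilyloxy)-3-hydroxypropyl]-3-[(2Z)-3-iodobut-2-en-1-yl]-3-methylcyclopentan-1-one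
Product: 15 (3S)-3-(tert-butyldimethylsilyloxy)-3-[(1S,2R)-2-[(2Z)-3-iodobut-2-en-1-yl]-2-methyl-5-oxocyclopentyl]propanoic acid, via aldehyde 14 (not isolated)
Conditions: TEMPO (cat.), PhI(OAc)2, MeCN/H2O, rt
Reagents that add atoms: water, O
Why: Oxoammonium (TEMPO) oxidation with PhI(OAc)2 in aqueous acetonitrile takes the primary alcohol through aldehyde 14 and its hydrate to the acid and leaves alkenyl iodide, ketone and silyl ether untouched.

Step 8
Reactants: 15 (3S)-3-(tert-butyldimethylsilyloxy)-3-[(1S,2R)-2-[(2Z)-3-iodobut-2-en-1-yl]-2-methyl-5-oxocyclopentyl]propanoic acid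
Product: 17 1,3-dioxoisoindolin-2-yl (3S)-3-(tert-butyldimethylsilyloxy)-3-[(1S,2R)-2-[(2Z)-3-iodobut-2-en-1-yl]-2-methyl-5-oxocyclopentyl]propanoate, via O-acylisourea 16 (not isolated)
Conditions: N-hydroxyphthalimide, N,N′-diisopropylcarbodiimide, DMAP (cat.), CH2Cl2, rt
Reagents that add atoms: N-hydroxyphthalimide, ON1C(=O)c2ccccc2C1=O
Why: Carbodiimide (Steglich-type) esterification through O-acylisourea 16 gives the redox-active N-acyloxyphthalimide.

Step 9
Reactants: 17 1,3-dioxoisoindolin-2-yl (3S)-3-(tert-butyldimethylsilyloxy)-3-[(1S,2R)-2-[(2Z)-3-iodobut-2-en-1-yl]-2-methyl-5-oxocyclopentyl]propanoate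
Product: 19 (3aS,4S,8aR)-4-(tert-butyldimethylsilyloxy)-6,8a-dimethyl-1,2,3a,4,5,8-hexahydroazulen-3(8aH)-one, via primary C7 radical 18 (not isolated)
Conditions: NiCl2·6H2O (cat.), 2,2′-bipyridine, AgNO3 (cat.), LiCl, DMF (high dilution), sacrificial Mg anode, reticulated vitreous carbon cathode, constant current, rt
Reagents that add atoms: none
Why: Proposed new method: single-electron reduction of the N-acyloxyphthalimide (by low-valent nickel or at the silver-coated cathode) expels CO2 and phthalimide and leaves the primary C7 radical 18, while zerovalent nickel carrying bipyridine inserts into the C8–I bond with retention of the Z geometry; the alkenylnickel centre captures the radical of the same molecule and the C7–C8 bond forms by reductive elimination from trivalent nickel. The closest known reaction is the intermolecular nickel-electrocatalytic decarboxylative alkenylation of redox-active esters with alkenyl halides, and what is new is its intramolecular, ring-closing use. The seven-membered ring closes by C(sp3)–C(sp2) reductive elimination from an eight-membered nickelacycle and not by radical addition to the alkene, so the 6-exo preference of a hept-6-enyl radical should not decide the outcome. No stereocentre is formed: the alkenyl iodide already has iodine cis to C10, the geometry the ring requires, and the C6 silyloxy group should survive because radical capture and reductive elimination are faster than β-elimination. The selectivity needed is ring closure over intermolecular coupling and over simple reduction of the radical, which high dilution, slow electrolysis and the quaternary C1 holding both chains on adjacent ring carbons should secure.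

Step 10
Reactants: 19 (3aS,4S,8aR)-4-(tert-butyldimethylsilyloxy)-6,8a-dimethyl-1,2,3a,4,5,8-hexahydroazulen-3(8aH)-one
Product: 20 (3aS,4S,8aR)-4-hydroxy-6,8a-dimethyl-1,2,3a,4,5,8-hexahydroazulen-3(8aH)-one
Conditions: HF·pyridine, THF, 0 °C → rt
Reagents that add atoms: none
Why: Acidic fluoride cleaves the secondary silyl ether without the β-elimination or retro-aldol cleavage that basic fluoride could cause.

Step 11
Reactants: 20 (3aS,4S,8aR)-4-hydroxy-6,8a-dimethyl-1,2,3a,4,5,8-hexahydroazulen-3(8aH)-one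
Product: 21 (8aR)-6,8a-dimethyl-1,2,8,8a-tetrahydroazulene-3,4(3aH,5H)-dione
Conditions: Dess–Martin periodinane, CH2Cl2, rt
Reagents that add atoms: none
Why: Dess–Martin oxidation of the β-hydroxy ketone gives the enolised 1,3-diketone, which removes the C5 and C6 stereocentres from step 3 so that all aldol diastereomers converge on one compound.

Step 12
Reactants: 21 (8aR)-6,8a-dimethyl-1,2,8,8a-tetrahydroazulene-3,4(3aH,5H)-dione
Product: 22 (8aR)-4-(tert-butyldimethylsilyloxy)-6,8a-dimethyl-1,2,8,8a-tetrahydroazulen-3(5H)-one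
Conditions: TBSOTf, Et3N, CH2Cl2, −78 → 0 °C
Reagents that add atoms: tert-butyldimethylsilyl triflate, CC(C)(C)[Si](C)(C)OS(=O)(=O)C(F)(F)F
Why: O-silylation of the enolised 1,3-diketone, with silyl groups free to equilibrate between the two oxygens, should give the enol ether whose C5=C6 double bond is exocyclic to the cyclopentanone and endocyclic in the seven-membered ring (the preferred enol of a 2-acylcyclopentanone), which leaves the C4 ketone as the only free carbonyl.

Step 13
Reactants: 22 (8aR)-4-(tert-butyldimethylsilyloxy)-6,8a-dimethyl-1,2,8,8a-tetrahydroazulen-3(5H)-one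
Product: 24 (3R,3aR,8aR)-3-hydroxy-6,8a-dimethyl-3-(propan-2-yl)-1,2,3,3a,8,8a-hexahydroazulen-4(5H)-one, via chloromagnesium alkoxide 23 (not isolated)
Conditions: iPrMgCl, LaCl3·2LiCl, THF, −20 °C; then TBAF, AcOH, THF, 0 °C
Reagents that add atoms: isopropylmagnesium chloride, CC(C)[Mg]Cl
Why: Lanthanide-promoted 1,2-addition of the Grignard reagent to the C4 carbonyl of the vinylogous silyl ester (the addition used in the Stork–Danheiser sequence) should occur anti to the angular C1 methyl, the only group over the planar alkylidene-cyclopentanone, which sets C4 (isopropyl α, hydroxyl β); buffered fluoride then releases the C6 ketone from 23, and C5, epimerisable next to that ketone, should settle in the trans-fused form with C6 trans to isopropyl and a hydrogen bond from C4–OH to C6=O.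

Step 14
Reactants: 24 (3R,3aR,8aR)-3-hydroxy-6,8a-dimethyl-3-(propan-2-yl)-1,2,3,3a,8,8a-hexahydroazulen-4(5H)-one
Product: 26 (3R,3aS,4S,8aR)-6,8a-dimethyl-3-(propan-2-yl)-1,2,3,3a,4,5,8,8a-octahydroazulene-3,4-diol, via alkoxydiacetoxyborohydride 25 (not isolated)
Conditions: Me4NBH(OAc)3, MeCN/AcOH, −30 °C
Reagents that add atoms: none
Why: Evans–Saksena reduction: the tertiary C4 hydroxyl exchanges onto boron (25) and hydride is delivered intramolecularly to the β-face of the C6 carbonyl, which gives the 1,3-anti diol (6α-OH).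

Step 15
Reactants: 26 (3R,3aS,4S,8aR)-6,8a-dimethyl-3-(propan-2-yl)-1,2,3,3a,4,5,8,8a-octahydroazulene-3,4-diol
Product: 27 (1R,4R,5S,6S,8R,9S)-8,9-epoxydaucane-4,6-diol (daucane numbering as in the overview)
Conditions: VO(acac)2 (cat.), t-BuOOH, CH2Cl2, 0 °C → rt
Reagents that add atoms: tert-butyl hydroperoxide, CC(C)(C)OO
Why: Vanadium-catalysed epoxidation with t-BuOOH directed by the homoallylic C6 hydroxyl delivers oxygen to the α-face of the C8=C9 alkene, which is also the face away from the angular methyl, and so sets C8 (R) and C9 (S).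

Step 16
Reactants: 27 (1R,4R,5S,6S,8R,9S)-8,9-epoxydaucane-4,6-diol; 28 3,4-dimethoxybenzoyl chloride
Product: 29 (1R,4R,5S,6S,8R,9S)-8,9-epoxy-4-hydroxydaucan-6-yl 3,4-dimethoxybenzoate
Conditions: Et3N, DMAP (cat.), CH2Cl2, 0 °C → rt
Reagents that add atoms: none
Why: DMAP-catalysed acylation esterifies the secondary C6 hydroxyl, while the tertiary C4 hydroxyl is too hindered to react and the oxirane survives the basic, non-nucleophilic conditions.

**Compound list**

1 | 3-ethoxycyclopent-2-en-1-one | CCOC1=CC(=O)CC1 | starting material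
2 | bromomagnesium alkoxide of 1-allyl-3-ethoxycyclopent-2-en-1-ol (racemic 1,2-adduct) | CCOC1=CC(CC=C)(O[Mg]Br)CC1 | intermediate
3 | 3-allylcyclopent-2-en-1-one | C=CCC1=CC(=O)CC1 | intermediate
4 | dimethylaluminium enolate of (R)-3-allyl-3-methylcyclopentanone | C[Al](C)OC1=C[C@@](C)(CC=C)CC1 | intermediate
5 | (R)-3-allyl-3-methyl-1-(trimethylsilyloxy)cyclopent-1-ene | C[Si](C)(C)OC1=C[C@@](C)(CC=C)CC1 | intermediate
6 | 3-(tert-butyldimethylsilyloxy)propanal | CC(C)(C)[Si](C)(C)OCCC=O | starting material
7 | lithium enolate of (R)-3-allyl-3-methylcyclopentanone (C4–C5 enolate) | [Li]OC1=C[C@@](C)(CC=C)CC1 | intermediate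
8 | lithium aldolate of 7 and 6 (anti, major diastereomer) | CC(C)(C)[Si](C)(C)OCC[C@H](O[Li])[C@H]1C(=O)CC[C@]1(C)CC=C | intermediate
9 | (2S,3R)-3-allyl-2-[(1S)-1,3-bis(tert-butyldimethylsilyloxy)propyl]-3-methylcyclopentan-1-one | CC(C)(C)[Si](C)(C)OCC[C@H](O[Si](C)(C)C(C)(C)C)[C@H]1C(=O)CC[C@]1(C)CC=C | intermediate
10 | (2S,3R)-2-[(1S)-1,3-bis(tert-butyldimethylsilyloxy)propyl]-3-(2,3-dihydroxypropyl)-3-methylcyclopentan-1-one (both epimers at the new carbinol) | CC(C)(C)[Si](C)(C)OCC[C@H](O[Si](C)(C)C(C)(C)C)[C@H]1C(=O)CC[C@]1(C)CC(O)CO | intermediate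
11 | 2-[(1R,2S)-2-[(1S)-1,3-bis(tert-butyldimethylsilyloxy)propyl]-1-methyl-3-oxocyclopentyl]acetaldehyde | CC(C)(C)[Si](C)(C)OCC[C@H](O[Si](C)(C)C(C)(C)C)[C@H]1C(=O)CC[C@]1(C)CC=O | intermediate
12 | (2S,3R)-2-[(1S)-1,3-bis(tert-butyldimethylsilyloxy)propyl]-3-[(2Z)-3-iodobut-2-en-1-yl]-3-methylcyclopentan-1-one | CC(C)(C)[Si](C)(C)OCC[C@H](O[Si](C)(C)C(C)(C)C)[C@H]1C(=O)CC[C@]1(C)C/C=C(/C)I | intermediate
13 | (2S,3R)-2-[(1S)-1-(tert-butyldimethylsilyloxy)-3-hydroxypropyl]-3-[(2Z)-3-iodobut-2-en-1-yl]-3-methylcyclopentan-1-one | OCC[C@H](O[Si](C)(C)C(C)(C)C)[C@H]1C(=O)CC[C@]1(C)C/C=C(/C)I | intermediate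
14 | (3S)-3-(tert-butyldimethylsilyloxy)-3-[(1S,2R)-2-[(2Z)-3-iodobut-2-en-1-yl]-2-methyl-5-oxocyclopentyl]propanal | O=CC[C@H](O[Si](C)(C)C(C)(C)C)[C@H]1C(=O)CC[C@]1(C)C/C=C(/C)I | intermediate
15 | (3S)-3-(tert-butyldimethylsilyloxy)-3-[(1S,2R)-2-[(2Z)-3-iodobut-2-en-1-yl]-2-methyl-5-oxocyclopentyl]propanoic acid | OC(=O)C[C@H](O[Si](C)(C)C(C)(C)C)[C@H]1C(=O)CC[C@]1(C)C/C=C(/C)I | intermediate
16 | O-acylisourea of 15 and N,N′-diisopropylcarbodiimide | CC(C)N=C(NC(C)C)OC(=O)C[C@H](O[Si](C)(C)C(C)(C)C)[C@H]1C(=O)CC[C@]1(C)C/C=C(/C)I | intermediate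
17 | 1,3-dioxoisoindolin-2-yl ester of 15 (redox-active ester) | O=C(C[C@H](O[Si](C)(C)C(C)(C)C)[C@H]1C(=O)CC[C@]1(C)C/C=C(/C)I)ON1C(=O)c2ccccc2C1=O | intermediate
18 | primary C7 radical from 17 after loss of CO2 and phthalimide | [CH2][C@H](O[Si](C)(C)C(C)(C)C)[C@H]1C(=O)CC[C@]1(C)C/C=C(/C)I | intermediate
19 | (3aS,4S,8aR)-4-(tert-butyldimethylsilyloxy)-6,8a-dimethyl-1,2,3a,4,5,8-hexahydroazulen-3(8aH)-one (C4 ketone, 6α-silyloxy, C8=C9 alkene, trans-fused) | CC(C)(C)[Si](C)(C)O[C@H]1CC(C)=CC[C@@]2(C)CCC(=O)[C@H]12 | intermediate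
20 | (3aS,4S,8aR)-4-hydroxy-6,8a-dimethyl-1,2,3a,4,5,8-hexahydroazulen-3(8aH)-one | O[C@H]1CC(C)=CC[C@@]2(C)CCC(=O)[C@H]12 | intermediate
21 | (8aR)-6,8a-dimethyl-1,2,8,8a-tetrahydroazulene-3,4(3aH,5H)-dione (C5 enolised, not a fixed stereocentre) | O=C1CC(C)=CC[C@@]2(C)CCC(=O)C12 | intermediate
22 | (8aR)-4-(tert-butyldimethylsilyloxy)-6,8a-dimethyl-1,2,8,8a-tetrahydroazulen-3(5H)-one (C5=C6 silyl enol ether, C4 ketone) | CC(C)(C)[Si](C)(C)OC1=C2C(=O)CC[C@]2(C)CC=C(C)C1 | intermediate
23 | chloromagnesium alkoxide of (3R,8aR)-4-(tert-butyldimethylsilyloxy)-6,8a-dimethyl-3-(propan-2-yl)-1,2,3,5,8,8a-hexahydroazulen-3-ol | CC(C)(C)[Si](C)(C)OC1=C2[C@](O[Mg]Cl)(C(C)C)CC[C@]2(C)CC=C(C)C1 | intermediate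
24 | (3R,3aR,8aR)-3-hydroxy-6,8a-dimethyl-3-(propan-2-yl)-1,2,3,3a,8,8a-hexahydroazulen-4(5H)-one | O=C1CC(C)=CC[C@@]2(C)CC[C@@](O)(C(C)C)[C@H]12 | intermediate
25 | tetramethylammonium alkoxydiacetoxyborohydride of 24 (boron on the C4 oxygen) | O=C1CC(C)=CC[C@@]2(C)CC[C@@](O[BH-](OC(C)=O)OC(C)=O)(C(C)C)[C@H]12.C[N+](C)(C)C | intermediate
26 | (3R,3aS,4S,8aR)-6,8a-dimethyl-3-(propan-2-yl)-1,2,3,3a,4,5,8,8a-octahydroazulene-3,4-diol (jaeschkeanadiol) | O[C@H]1CC(C)=CC[C@@]2(C)CC[C@@](O)(C(C)C)[C@H]12 | intermediate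
27 | (1R,4R,5S,6S,8R,9S)-8,9-epoxydaucane-4,6-diol (8α,9α-epoxide of 26) | O[C@H]1C[C@@]2(C)O[C@H]2C[C@@]3(C)CC[C@@](O)(C(C)C)[C@H]13 | intermediate
28 | 3,4-dimethoxybenzoyl chloride | COc1ccc(C(Cl)=O)cc1OC | starting material
29 | (1R,4R,5S,6S,8R,9S)-8,9-epoxy-4-hydroxydaucan-6-yl 3,4-dimethoxybenzoate (CNP0251065.1) | COc1ccc(C(=O)O[C@H]2C[C@@]3(C)O[C@H]3C[C@@]3(C)CC[C@@](O)(C(C)C)[C@H]23)cc1OC | target

**Step count and risks**

Total step count: 16. Longest linear sequence: 16 steps (1 → 29); 6 and 28 enter as commercial compounds.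

Steps most likely to fail:

1. Step 9 (bears the label). The ring closure may lose to intermolecular coupling, to hydrogen abstraction by the C7 radical before it reaches nickel, to 6-exo attack of the radical on C9, or to protodehalogenation of the alkenyl iodide. Fallback (ring-closing metathesis at C8=C9 in place of the C7–C8 coupling, known chemistry): it sets out from 5 and comes back to the route at 19. 3-Methylbut-3-enal F1 is made beforehand from commercial 3-methylbut-3-en-1-ol with Dess–Martin periodinane. Enolate 7 (from 5 and MeLi) adds to it to give the methallyl hydroxy ketone F2, and silylation (TBSOTf, 2,6-lutidine) gives the diene silyl ether F3. Second-generation Grubbs catalyst (CH2Cl2, 40 °C) then joins the allyl group on C1 with the 1,1-disubstituted alkene and, with loss of ethylene, should give 19.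

2. Step 12. Silylation may occur on the C4 oxygen, or the silyl group may migrate or hydrolyse, which would expose the wrong carbonyl to the Grignard reagent in step 13. Fallback (the C6 oxygen is removed and put back after the C4 carbinol is made): it sets out from 19 and comes back at 24. DBU eliminates the silanol from 19 to give the dienone F4. iPrMgCl with LaCl3·2LiCl adds to its only carbonyl, anti to the angular methyl, to give the tertiary dienol F5. Hydroxyl-directed epoxidation (VO(acac)2, t-BuOOH) of the allylic C5=C6 alkene gives the epoxy alcohol F6. Reductive opening with Cp2TiCl (trivalent titanium, from Cp2TiCl2 and Zn) and 1,4-cyclohexadiene cleaves the C5–O bond and gives the 1,3-diol F7. Dess–Martin oxidation of its secondary hydroxyl gives 24, where C5 equilibrates as in step 13.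

3. Step 13. The Grignard reagent may deprotonate C7 instead of adding, addition to the hindered vinylogous ester carbonyl may be slow or poorly face-selective, and release of the ketone may be followed by dehydration or retro-aldol cleavage. Fallback (smaller sp2 nucleophile, then hydrogenation): it sets out from 22 and comes back at 24. Isopropenylmagnesium bromide with LaCl3·2LiCl, followed by TBAF/AcOH, gives the isopropenyl carbinol F8. Hydrogenation with RhCl(PPh3)3 and H2 reduces only the 1,1-disubstituted alkene and leaves the trisubstituted ring alkene, giving 24.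

Further compounds
F1 | step 9 | 3-methylbut-3-enal | CC(=C)CC=O
F2 | step 9 | (2S,3R)-3-allyl-2-[(1S)-1-hydroxy-3-methylbut-3-en-1-yl]-3-methylcyclopentan-1-one (major diastereomer) | CC(=C)C[C@H](O)[C@H]1C(=O)CC[C@]1(C)CC=C
F3 | step 9 | tert-butyldimethylsilyl ether of F2 | CC(=C)C[C@H](O[Si](C)(C)C(C)(C)C)[C@H]1C(=O)CC[C@]1(C)CC=C
F4 | step 12 | (8aR)-6,8a-dimethyl-1,2,8,8a-tetrahydroazulen-3(5H)-one (C5=C6 enone, C8=C9 alkene) | O=C1CC[C@]2(C)CC=C(C)CC=C12
F5 | step 12 | (3R,8aR)-6,8a-dimethyl-3-(propan-2-yl)-1,2,3,5,8,8a-hexahydroazulen-3-ol | CC(C)[C@]1(O)CC[C@]2(C)CC=C(C)CC=C12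
F6 | step 12 | C5–C6 β-epoxide of F5 (oxygen syn to the C4 hydroxyl) | CC(C)[C@]1(O)CC[C@]2(C)CC=C(C)C[C@H]3O[C@@]123
F7 | step 12 | (3R,4R,8aR)-6,8a-dimethyl-3-(propan-2-yl)-1,2,3,3a,4,5,8,8a-octahydroazulene-3,4-diol (6β-hydroxyl, C5 epimers) | CC(C)[C@]1(O)CC[C@]2(C)CC=C(C)C[C@@H](O)C12
F8 | step 13 | (3S,3aR,8aR)-3-hydroxy-6,8a-dimethyl-3-(prop-1-en-2-yl)-1,2,3,3a,8,8a-hexahydroazulen-4(5H)-one | O=C1CC(C)=CC[C@@]2(C)CC[C@@](O)(C(C)=C)[C@H]12
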